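| setting | green | blue | grey | flask |
|---|---|---|---|---|
| left-handed substrate | 0.070 M | 0.11 M | 0.050 M | 0.050 M |
| right-handed substrate | 0.070 M | 0.11 M | 0.050 M | 0.050 M |
| reagent | 0.15 M | 0.15 M | 0.30 M | 0.150 M |
| catalyst | 0.10 mM | 0.10 mM | 0.10 mM | 0.10 mM |
| remark | run made earlier | run made earlier | run made earlier |  |

- green (time / min: left-handed product / %, left-handed substrate / %): 5.00: 20.9, 29.5; 12.0: 25.5, 24.5; 25.0: 29.2, 20.0; 40.0: 30.1, 20.1
- blue (time / min: left-handed product / %, left-handed substrate / %): 5.00: 19.4, 30.8; 12.0: 23.8, 26.8; 25.0: 24.2, 24.9; 40.0: 25.5, 24.5
- grey (time / min: left-handed product / %, left-handed substrate / %): 3.00: 23.9, 26.1; 6.00: 30.3, 18.9; 15.0: 36.1, 14.1; 40.0: 39.5, 9.9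

(scatter of a reading: 0.5 percentage points)

1. apparent order in reagent when 5.0% of the left-handed substrate and right-handed substrate together are converted (percent change of the rate of making left-handed product for one percent more reagent charged)
2. apparent order in catalyst when 5.0% of the left-handed substrate and right-handed substrate together are converted (percent change of the rate of making left-handed product for one percent more catalyst charged)

- catalyst is single-handed; left-handed substrate and right-handed substrate are mirror images of each other, charged as a racemate, each of them at the stated concentration
- the earlier runs were read with a standard deviation of 0.5 percentage points
- steps that have been proposed: reagent + catalyst + left-handed substrate -> catalyst + left-handed product; reagent + catalyst + right-handed substrate -> catalyst + right-handed product; 2 catalyst <-> resting dimer; 2 reagent -> homo dimer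
- no earlier run changes the charge of catalyst; that part of a forecast is a guess

1. I call the point at which 5.0% of both substrates together is converted the mark. I take the rate of making left-handed product there to follow the reagent still present, so I read two rates from the grey run. I assume that the logarithmic fall of left-handed substrate runs in proportion to reagent and that reagent falls by forming homo dimer.

2. The logarithmic fall of left-handed substrate runs at 0.217 /min over the first interval and 0.108 /min over the second. For a second-order loss of reagent, the reciprocal of this rate rises in a straight line. Extrapolating these two readings to the start, I read a pseudo-first-order rate of about 0.440 /min.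

3. The ratio of that rate to reagent's own rate of loss is the race number 0.641. Reagent's loss rate in the grey run is therefore 0.686 /min. The flask has the catalyst charge of the grey run, and I take both rates to scale with reagent, so I carry the race number over to the flask, where the loss rate comes to 0.343 /min.

4. At the mark in the flask I take left-handed substrate to have lost 7.50% of its own charge. That gives about 0.117 as the reagent's loss rate multiplied by the time to the mark.

5. I reckon the order in reagent at 1.04, counting the reagent used in conversion. In my reckoning working catalyst enters the rate directly and also through the race number, which sets the reagent still present at the mark, so its order is multiplied by 1.10. With the forecast's guessed order of 0.75 for working catalyst, I get 0.829.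

6. The forecast gives 1.03 in reagent and 0.85 in catalyst, the second above my reckoning, saying “Faster catalysis wastes less reagent”.

    reagent + catalyst + left-handed substrate → catalyst + left-handed product (k = 374 /M²/s)
    reagent + catalyst + right-handed substrate → catalyst + right-handed product (k = 173 /M²/s)
    2 catalyst ⇌ resting dimer (K = 4000 /M, k = 394 /M/s)
    2 reagent → homo dimer (k = 0.0204 /M/s)

The flask gives 1.1 in reagent and 0.87 in catalyst. At the start of the flask, homo dimer formation uses reagent 3.3 times as fast as the left-handed step does. The race number puts left-handed substrate in the flask at 31.8% after 3.00 min, against 33.1% in the flask itself. In the green run, which has the same reagent and catalyst charges, it gives 26.4% after 5.00 min, against 29.5% read.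

(The numbers in the tables are calculated for substances that don't exist.)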